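The route rests on making the benzene ring last. That ring is a hydroquinone monoether in which O1 on C8a stands para to the hydroxyl on C6, exactly what a Cr(CO)5 alkoxycarbene, an alkyne and one CO ligand assemble. In a single operation the benzannulation forms C8a–C8, C7–C6 and C6–C5, fuses the arene onto the finished oxygen ring and leaves silicon at C7 as the handle for bromine. The precursor 11 is a six-membered cyclic Cr(CO)5 carbene complex: C8a is the carbene carbon, O1 ties it to the (S)-configured C2 inherited from (S)-linalool, and C4a bears the exocyclic methylene that becomes C5. The C4 ketone follows by benzylic oxidation.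

Key step: step 8

Assumption: (S)-(+)-linalool is bought in high enantiomeric purity; it is the only source of chirality, and no step breaks a bond at its carbinol carbon, which becomes C2.
Atom labels (O1, C2 … C8a) are those of the chroman-4-one target and are used for the same atoms in all earlier compounds.

Step 1
Reactants: 1 (S)-linalool
Product: 2 (5S)-5-methyl-5-(4-methylpent-3-en-1-yl)oxolan-2-ol (lactol; both anomers)
Conditions: Rh(acac)(CO)2 (0.5 mol %), PPh3 (5 mol %), CO/H2 (1:1, 40 bar), toluene, 60 °C
Reagents that add atoms: carbon monoxide, [C-]#[O+]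
Why: Hydroformylation: the quaternary carbinol carbon next to the vinyl group sends the formyl group to the terminal carbon, the trisubstituted alkene is too hindered to react, and the γ-hydroxy aldehyde closes at once to the lactol without touching the stereocentre (the anomeric mixture is erased in step 2).

Step 2
Reactants: 2 lactol
Product: 3 (5S)-5-methyl-5-(4-methylpent-3-en-1-yl)oxolan-2-one
Conditions: TEMPO (10 mol %), PhI(OAc)2 (1.2 equiv), CH2Cl2, rt
Reagents that add atoms: none
Why: Oxoammonium (TEMPO) oxidation of a lactol to the lactone spares the alkene and locks the future O1 in an ester, so that the two tertiary hydroxyl groups of the skeleton are never free in the same molecule.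

Step 3
Reactants: 3 alkenyl lactone
Product: 4 (5S)-5-(4-hydroxy-4-methylpentyl)-5-methyloxolan-2-one
Conditions: Co(acac)2 (20 mol %), PhSiH3 (2.5 equiv), O2 (1 atm), THF, rt
Reagents that add atoms: dioxygen, O=O
Why: Mukaiyama hydration (hydrogen-atom transfer from the Co–H species made from Co(acac)2 and PhSiH3, capture of the tertiary radical by O2, reduction of the peroxide by the silane) gives the Markovnikov tertiary alcohol, runs before any alkyne is present, and avoids the cationic ether-forming cyclisations typical of linalool-type substrates.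

Step 4
Reactants: 4 hydroxy lactone
Product: 5 (5S)-5-methyl-5-(4-methyl-4-triethylsilyloxypentyl)oxolan-2-one
Conditions: TESOTf (1.3 equiv), 2,6-lutidine (2 equiv), CH2Cl2, −78 to 0 °C
Reagents that add atoms: triethylsilyl trifluoromethanesulfonate, CC[Si](CC)(CC)OS(=O)(=O)C(F)(F)F
Why: Silyl triflate silylation of the only hydroxyl group present; a triethylsilyl ether on a tertiary carbinol should survive hydride, carbonate, butyllithium and warm THF and still leave in dilute acid.

Step 5
Reactants: 5 silyloxy lactone
Product: 7 (5S)-5,9-dimethyl-9-(triethylsilyloxy)dec-1-yn-5-ol, via silyloxy lactol 6 (not isolated)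
Conditions: i-Bu2AlH (1.1 equiv), CH2Cl2, −78 °C; MeOH, then K2CO3 (3 equiv), dimethyl (1-diazo-2-oxopropyl)phosphonate (1.5 equiv), −78 °C to rt
Reagents that add atoms: dimethyl (1-diazo-2-oxopropyl)phosphonate, COP(=O)(OC)C(=[N+]=[N-])C(C)=O
Why: Partial reduction of a γ-lactone followed by Seyferth–Gilbert homologation with the Ohira–Bestmann reagent on the ring-opened hydroxy aldehyde is a known one-flask lactone-to-alkynol sequence, and it frees the C2 hydroxyl only now, when the other alcohol is already capped.

Step 6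
Reactants: 7 alkynol; 8 hexacarbonylchromium
Product: 9 pentacarbonyl[(6S)-6-methyl-6-(4-methyl-4-triethylsilyloxypentyl)oxan-2-ylidene]chromium
Conditions: Cr(CO)6 (1.5 equiv), hν (Hg lamp, Pyrex), THF, rt, Ar purge; then 7, rt, dark, 16 h
Reagents that add atoms: none
Why: Alkynol cycloisomerisation at a Cr(CO)5 fragment: the terminal alkyne rearranges to the vinylidene complex and the tethered C2 hydroxyl adds to its electrophilic α-carbon (the future C8a), the established entry to 2-oxacyclopentylidene and 2-oxacyclohexylidene complexes, so the pyran ring closes through a new O1–C8a bond while the C2–O bond and its configuration stay as they are.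

Step 7
Reactants: 9 cyclic carbene complex
Product: 11 pentacarbonyl[(6S)-6-methyl-3-methylidene-6-(4-methyl-4-triethylsilyloxypentyl)oxan-2-ylidene]chromium, via methoxymethyl carbene complex 10 (not isolated)
Conditions: n-BuLi (1.05 equiv), THF, −78 °C; MeOCH2Cl (1.2 equiv), −78 to −20 °C; crude on basic Al2O3, Et2O, rt
Reagents that add atoms: chloromethyl methyl ether, COCCl
Why: α-Deprotonation of a Fischer carbene complex at C4a, alkylation of the anion with chloromethyl methyl ether and E1cB loss of methanol on basic alumina is the sequence known for α-methylene-2-oxacycloalkylidene complexes.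

Step 8
Reactants: 11 α-methylene carbene complex; 12 trimethylsilylacetylene
Product: 14 (2S)-2-methyl-2-(4-methyl-4-triethylsilyloxypentyl)-7-trimethylsilylchroman-6-ol, via tricarbonylchromium arene complex 13 (not isolated)
Conditions: 12 (3 equiv), degassed THF (0.05 M), sealed tube, 50 °C, 16 h; then air, Et2O, rt, light
Reagents that add atoms: none
Why: Proposed new method: warming expels one cis CO ligand, the alkyne binds and inserts into the Cr=C8a bond, a CO ligand migrates onto the new carbene carbon C7 to give a chromium-bound dienylketene, and a 6π-electrocyclisation joins the ketene carbon C6 to the methylene carbon C5 before tautomerisation gives the phenol as its Cr(CO)3 complex 13, which air strips to 14. The closest known reaction type is the Dötz benzannulation of acyclic and cycloalkenyl alkoxycarbene Cr(CO)5 complexes with alkynes to 4-alkoxyphenols, whereas a complex whose alkoxy oxygen and alkenyl carbon sit in one oxacyclohexylidene ring next to an exocyclic methylene has not been tried. The single new ring, the benzene ring, closes by that 6π-electrocyclisation, and because C8a and C4a are neighbours in the pyran ring the Cr=C8a and C4a=C5 bonds are locked s-cis, so the triene is preorganised. No stereocentre is formed, and C2 keeps all four bonds because the medium is neutral and aprotic and cannot ionise the tertiary C2–O1 bond. The step needs regioselective insertion, which the bulk of the trimethylsilyl group secures by taking the place next to the CO-derived C6 while the CH terminus bonds to C8a. It also needs CO insertion to outrun five-ring closure, which chromium as the metal, the alkoxy donor and a coordinating solvent favour for alkenyl complexes.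

Step 9
Reactants: 14 7-silylchroman-6-ol
Product: 15 (2S)-7-bromo-2-methyl-2-(4-methyl-4-triethylsilyloxypentyl)chroman-6-ol
Conditions: NBS (1.0 equiv), MeCN, −20 to 0 °C, dark
Reagents that add atoms: N-bromosuccinimide, O=C1CCC(=O)N1Br
Why: Electrophilic ipso-bromodesilylation: the free C6 hydroxyl activates its ortho position C7 and the β-silicon effect stabilises the ipso Wheland intermediate, so bromine should replace silicon in preference to hydrogen at C5 or C8.

Step 10
Reactants: 15 bromophenol
Product: 16 (2S)-7-bromo-2-methyl-2-(4-methyl-4-triethylsilyloxypentyl)chroman-6-yl acetate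
Conditions: Ac2O (1.5 equiv), pyridine, 0 °C to rt
Reagents that add atoms: acetic anhydride, CC(=O)OC(C)=O
Why: Standard O-acetylation of a phenol; the ester lowers the electron density of the hydroquinone ether so that step 11 cannot turn it into a quinone.

Step 11
Reactants: 16 chromanyl acetate
Product: 17 (2S)-7-bromo-2-methyl-2-(4-methyl-4-triethylsilyloxypentyl)-4-oxochroman-6-yl acetate
Conditions: Rh2(cap)4 (1 mol %, cap = caprolactamate), t-BuOOH (70 % aq, 5 equiv), NaHCO3 (0.5 equiv), ClCH2CH2Cl, 40 °C
Reagents that add atoms: tert-butyl hydroperoxide, CC(C)(C)OO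
Why: Benzylic C–H oxidation by tert-butylperoxyl radicals is a known way from benzo-fused methylene compounds to aryl ketones; C4 is the only benzylic position, its radical is stabilised by the ortho oxygen O1, and the buffered medium should spare silyl ether, acetate and C2.

Step 12
Reactants: 17 protected chromanone
Product: 19 (2S)-7-bromo-6-hydroxy-2-(4-hydroxy-4-methylpentyl)-2-methylchroman-4-one (CNP0351288.1), via acetoxy alcohol 18 (not isolated)
Conditions: HCl (0.5 M in MeOH), 0 °C to rt
Reagents that add atoms: none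
Why: Acid-catalysed methanolysis removes the triethylsilyl ether quickly and transesterifies the aryl acetate more slowly; base is avoided because a 2,2-disubstituted chroman-4-one can open by retro-oxa-Michael reaction and re-close with loss of the C2 configuration.

Compound list
1 | (S)-linalool | CC(C)=CCC[C@@](O)(C)C=C | starting material
2 | (5S)-5-methyl-5-(4-methylpent-3-en-1-yl)oxolan-2-ol | CC(C)=CCC[C@@]1(C)CCC(O)O1 | intermediate
3 | (5S)-5-methyl-5-(4-methylpent-3-en-1-yl)oxolan-2-one | CC(C)=CCC[C@@]1(C)CCC(=O)O1 | intermediate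
4 | (5S)-5-(4-hydroxy-4-methylpentyl)-5-methyloxolan-2-one | CC(C)(O)CCC[C@@]1(C)CCC(=O)O1 | intermediate
5 | (5S)-5-methyl-5-(4-methyl-4-triethylsilyloxypentyl)oxolan-2-one | CC(C)(O[Si](CC)(CC)CC)CCC[C@@]1(C)CCC(=O)O1 | intermediate
6 | (5S)-5-methyl-5-(4-methyl-4-triethylsilyloxypentyl)oxolan-2-ol | CC(C)(O[Si](CC)(CC)CC)CCC[C@@]1(C)CCC(O)O1 | intermediate
7 | (5S)-5,9-dimethyl-9-(triethylsilyloxy)dec-1-yn-5-ol | CC(C)(O[Si](CC)(CC)CC)CCC[C@@](O)(C)CCC#C | intermediate
8 | hexacarbonylchromium, Cr(CO)6 | O=C=[Cr](=C=O)(=C=O)(=C=O)(=C=O)=C=O | starting material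
9 | pentacarbonyl[(6S)-6-methyl-6-(4-methyl-4-triethylsilyloxypentyl)oxan-2-ylidene]chromium | CC(C)(O[Si](CC)(CC)CC)CCC[C@@]1(C)CCCC(=[Cr](=C=O)(=C=O)(=C=O)(=C=O)=C=O)O1 | intermediate
10 | pentacarbonyl[(6S)-3-(methoxymethyl)-6-methyl-6-(4-methyl-4-triethylsilyloxypentyl)oxan-2-ylidene]chromium (both C3 epimers) | CC(C)(O[Si](CC)(CC)CC)CCC[C@@]1(C)CCC(COC)C(=[Cr](=C=O)(=C=O)(=C=O)(=C=O)=C=O)O1 | intermediate
11 | pentacarbonyl[(6S)-6-methyl-3-methylidene-6-(4-methyl-4-triethylsilyloxypentyl)oxan-2-ylidene]chromium | CC(C)(O[Si](CC)(CC)CC)CCC[C@@]1(C)CCC(=C)C(=[Cr](=C=O)(=C=O)(=C=O)(=C=O)=C=O)O1 | intermediate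
12 | trimethylsilylacetylene | C#C[Si](C)(C)C | starting material
13 | tricarbonyl(η6-arene)chromium complex of 14 (both faces; η6 bond written as two fragments) | CC(C)(O[Si](CC)(CC)CC)CCC[C@@]1(C)CCc2cc(O)c([Si](C)(C)C)cc2O1.O=C=[Cr](=C=O)=C=O | intermediate
14 | (2S)-2-methyl-2-(4-methyl-4-triethylsilyloxypentyl)-7-trimethylsilylchroman-6-ol | CC(C)(O[Si](CC)(CC)CC)CCC[C@@]1(C)CCc2cc(O)c([Si](C)(C)C)cc2O1 | intermediate
15 | (2S)-7-bromo-2-methyl-2-(4-methyl-4-triethylsilyloxypentyl)chroman-6-ol | CC(C)(O[Si](CC)(CC)CC)CCC[C@@]1(C)CCc2cc(O)c(Br)cc2O1 | intermediate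
16 | (2S)-7-bromo-2-methyl-2-(4-methyl-4-triethylsilyloxypentyl)chroman-6-yl acetate | CC(C)(O[Si](CC)(CC)CC)CCC[C@@]1(C)CCc2cc(OC(C)=O)c(Br)cc2O1 | intermediate
17 | (2S)-7-bromo-2-methyl-2-(4-methyl-4-triethylsilyloxypentyl)-4-oxochroman-6-yl acetate | CC(C)(O[Si](CC)(CC)CC)CCC[C@@]1(C)CC(=O)c2cc(OC(C)=O)c(Br)cc2O1 | intermediate
18 | (2S)-7-bromo-2-(4-hydroxy-4-methylpentyl)-2-methyl-4-oxochroman-6-yl acetate | CC(C)(O)CCC[C@@]1(C)CC(=O)c2cc(OC(C)=O)c(Br)cc2O1 | intermediate
19 | (2S)-7-bromo-6-hydroxy-2-(4-hydroxy-4-methylpentyl)-2-methylchroman-4-one | CC(C)(O)CCC[C@@]1(C)CC(=O)c2cc(O)c(Br)cc2O1 | target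

Total step count: 12. Longest linear sequence: 12 steps (1 to 19).

Steps most likely to fail

Step 8 (new method). The electron-poor exocyclic alkene of 11 may oligomerise before a CO ligand is lost. The sequence may also stall at the silicon-stabilised ketene stage, or the ring may close without CO insertion. The fallback uses known chemistry and a bought arene instead of a built one; it sets out from 1 and returns at 14.
- 4-Bromo-3-iodophenol is carbamoylated (Et2NCOCl, K2CO3, MeCN) to 4-bromo-3-iodophenyl N,N-diethylcarbamate F1.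
- Compound 1 is hydroborated at the vinyl group only with 9-BBN-H to the B-alkyl borane F2.
- B-alkyl Suzuki–Miyaura coupling at the carbon–iodine bond of F1 (PdCl2(dppf), K3PO4, THF/DMF/H2O) gives the bromoaryl tertiary alcohol F3.
- Intramolecular C–O coupling (Pd(OAc)2, 2-(di-tert-butylphosphino)-1,1'-binaphthyl, Cs2CO3, toluene, 80 °C) keeps the C2–O bond intact and gives the chroman-6-yl carbamate F4.
- Mukaiyama hydration as in step 3 gives the tertiary alcohol F5, and TESOTf/2,6-lutidine gives its triethylsilyl ether F6.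
- Carbamate-directed ortho-lithiation at the less hindered C7 (s-BuLi, TMEDA, THF, −78 °C) and a Me3SiCl quench give the 7-silyl carbamate F7.
- LiAlH4 in THF removes the carbamate to give 14.

Step 6. Vinylidene formation at chromium is slow for pentynols, the hindered tertiary hydroxyl adds sluggishly, and alkyne oligomerisation at the metal can take over. The fallback sets out from 5 and returns at 11, so it also replaces steps 5 and 7.
- MeLi (1.0 equiv, THF, −78 °C) opens the lactone to the hydroxy methyl ketone F8, which is in equilibrium with its cyclic hemiketal.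
- 2,4,6-Triisopropylbenzenesulfonyl hydrazide gives the trisylhydrazone F9.
- A Shapiro reaction (n-BuLi, 3.2 equiv, THF/TMEDA, −78 to 0 °C) gives the 2-lithio-1-alkene alkoxide F10, which adds to a CO ligand of 8 in the classical Fischer manner.
- Aqueous Me4NBr delivers the tetramethylammonium acylchromate F11.
- Acetyl bromide (CH2Cl2, −40 °C) turns it into the acetoxycarbene complex F12.
- On warming, the tethered C2 hydroxyl displaces the acetoxy group and closes the ring to 11 with the methylene group already in place.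

Step 11. Hydrogen abstraction next to a ring deactivated by bromine and acetoxy may be slow, so that conversion stalls or the acetate is lost by perhydrolysis. The fallback sets out from 16 and returns at 17.
- Wohl–Ziegler bromination (NBS, AIBN, PhCF3, 80 °C) gives the 4-bromochroman F13.
- Silver-assisted hydrolysis (Ag2CO3, acetone/H2O, rt) gives the chroman-4-ol F14.
- Dess–Martin periodinane (NaHCO3, CH2Cl2) oxidises it to 17.

Further compounds
F1 | step 8 | 4-bromo-3-iodophenyl N,N-diethylcarbamate | CCN(CC)C(=O)Oc1ccc(Br)c(I)c1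
F2 | step 8 | (3R)-1-(9-borabicyclo[3.3.1]nonan-9-yl)-3,7-dimethyloct-6-en-3-ol (same spatial arrangement as 1; descriptor changes because boron ranks below carbon) | CC(C)=CCC[C@@](O)(C)CCB1C2CCCC1CCC2
F3 | step 8 | 4-bromo-3-[(3S)-3-hydroxy-3,7-dimethyloct-6-en-1-yl]phenyl N,N-diethylcarbamate | CC(C)=CCC[C@@](O)(C)CCc1cc(OC(=O)N(CC)CC)ccc1Br
F4 | step 8 | (2S)-2-methyl-2-(4-methylpent-3-en-1-yl)chroman-6-yl N,N-diethylcarbamate | CC(C)=CCC[C@@]1(C)CCc2cc(OC(=O)N(CC)CC)ccc2O1
F5 | step 8 | (2S)-2-(4-hydroxy-4-methylpentyl)-2-methylchroman-6-yl N,N-diethylcarbamate | CC(C)(O)CCC[C@@]1(C)CCc2cc(OC(=O)N(CC)CC)ccc2O1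
F6 | step 8 | (2S)-2-methyl-2-(4-methyl-4-triethylsilyloxypentyl)chroman-6-yl N,N-diethylcarbamate | CC(C)(O[Si](CC)(CC)CC)CCC[C@@]1(C)CCc2cc(OC(=O)N(CC)CC)ccc2O1
F7 | step 8 | (2S)-2-methyl-2-(4-methyl-4-triethylsilyloxypentyl)-7-trimethylsilylchroman-6-yl N,N-diethylcarbamate | CC(C)(O[Si](CC)(CC)CC)CCC[C@@]1(C)CCc2cc(OC(=O)N(CC)CC)c([Si](C)(C)C)cc2O1
F8 | step 6 | (5S)-5-hydroxy-5,9-dimethyl-9-(triethylsilyloxy)decan-2-one | CC(C)(O[Si](CC)(CC)CC)CCC[C@@](O)(C)CCC(C)=O
F9 | step 6 | 2,4,6-triisopropylbenzenesulfonylhydrazone of F8 | CC(C)(O[Si](CC)(CC)CC)CCC[C@@](O)(C)CCC(C)=NNS(=O)(=O)c1c(C(C)C)cc(C(C)C)cc1C(C)C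
F10 | step 6 | lithium (5S)-2-lithio-5,9-dimethyl-9-(triethylsilyloxy)dec-1-en-5-olate | CC(C)(O[Si](CC)(CC)CC)CCC[C@@](O[Li])(C)CCC(=C)[Li]
F11 | step 6 | tetramethylammonium pentacarbonyl[(5S)-5-hydroxy-5,9-dimethyl-2-methylidene-9-(triethylsilyloxy)decanoyl]chromate | CC(C)(O[Si](CC)(CC)CC)CCC[C@@](O)(C)CCC(=C)C(=O)[Cr-](=C=O)(=C=O)(=C=O)(=C=O)=C=O.C[N+](C)(C)C
F12 | step 6 | acetoxycarbene complex from F11 | CC(C)(O[Si](CC)(CC)CC)CCC[C@@](O)(C)CCC(=C)C(OC(C)=O)=[Cr](=C=O)(=C=O)(=C=O)(=C=O)=C=O
F13 | step 11 | (2S)-4,7-dibromo-2-methyl-2-(4-methyl-4-triethylsilyloxypentyl)chroman-6-yl acetate (both C4 epimers) | CC(C)(O[Si](CC)(CC)CC)CCC[C@@]1(C)CC(Br)c2cc(OC(C)=O)c(Br)cc2O1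
F14 | step 11 | (2S)-7-bromo-4-hydroxy-2-methyl-2-(4-methyl-4-triethylsilyloxypentyl)chroman-6-yl acetate (both C4 epimers) | CC(C)(O[Si](CC)(CC)CC)CCC[C@@]1(C)CC(O)c2cc(OC(C)=O)c(Br)cc2O1
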